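**Retrosynthetic overview**

1. The strategy rests on the cyclohexane ring (C1′ bearing the oxane, C3′ H/Br, C4′ CH3/Cl, C6′ H/OH). Its C3′–Br and C4′–Cl bonds are trans and both equatorial, with Br cis to the C1′ substituent, the opposite of the diaxial adduct that BrCl gives with a C3′=C4′ olefin. Both C–halogen bonds are therefore made last, by substitution on the cyclic sulfate of a C3′,C4′ cis-diol: Br by inversion at C3′, Cl by bromine-assisted net retention at C4′.
2. The cis-diol is installed early by osmylation anti to the cis C1′/C6′ substituents and carried as an acetonide, so that no ring olefin competes when the oxane is closed.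
3. Oxane ring: 6-endo bromoetherification of a tertiary homoprenyl carbinol, which comes from chelation-controlled homoprenyl Grignard addition to a cis β-hydroxy methyl ketone.
4. Cyclohexene ring: Evans syn-aldol reaction (sets C1′ and C6′) followed by ring-closing metathesis forming C3′=C4′(CH3).
5. Ring order: cyclohexene (step 4), then oxane (step 10); the key step closes no ring.

Key step: step 15

Remark: locants used throughout are cyclohexane C1′ (bonded to the oxane carbon), C2′H2, C3′, C4′ (methyl-bearing), C5′H2, C6′ (carbinol), and oxane O1, C2 (quaternary, bonded to C1′), C5 (CHBr), C6 (CMe2). "Upper face" means the cyclohexane face anti to the C1′ and C6′ substituents. Aldehyde 5 is assumed to be usable as a freshly prepared solution.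

**Route**

Step 1
Reactants: 1 (R)-4-benzyloxazolidin-2-one; 2 pent-4-enoyl chloride
Product: 3 (4R)-4-benzyl-3-(pent-4-enoyl)-1,3-oxazolidin-2-one
Conditions: n-BuLi, THF, −78 °C; then 2, −78 → 0 °C
Reagents that add atoms: none
Why: N-acylation of the lithiated oxazolidinone by the acid chloride (standard imide formation) leaves the auxiliary stereocentre untouched.

Step 2
Reactants: 4 3-methylbut-3-en-1-ol
Product: 5 3-methylbut-3-enal
Conditions: Dess–Martin periodinane, CH2Cl2, 0 °C → rt; filtered, used at once as a CH2Cl2 solution
Reagents that add atoms: none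
Why: Dess–Martin oxidation of the primary alcohol under base-free conditions should give the β,γ-unsaturated aldehyde without moving the double bond into conjugation.

Step 3
Reactants: 3 (4R)-4-benzyl-3-(pent-4-enoyl)-1,3-oxazolidin-2-one; 5 3-methylbut-3-enal
Product: 7 (4R)-4-benzyl-3-[(2R,3S)-3-hydroxy-5-methyl-2-(prop-2-en-1-yl)hex-5-enoyl]-1,3-oxazolidin-2-one, via boron enolate 6 (not isolated)
Conditions: Bu2BOTf, iPr2NEt, CH2Cl2, 0 °C; then 5, −78 → 0 °C; pH 7 buffer, MeOH, H2O2
Reagents that add atoms: none
Why: Evans syn-aldol reaction, in which the (Z)-boron enolate 6 reacts through a closed Zimmerman–Traxler chair whose face is chosen by the (R)-benzyl group of the dipole-opposed auxiliary, setting C1′ (R) and C6′ (S) in the syn relationship that becomes cis on the ring.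

Step 4
Reactants: 7 aldol adduct
Product: 8 (4R)-4-benzyl-3-[(1R,6S)-6-hydroxy-4-methylcyclohex-3-ene-1-carbonyl]-1,3-oxazolidin-2-one
Conditions: second-generation Grubbs catalyst (H2IMes)(PCy3)Cl2Ru=CHPh (5 mol%), CH2Cl2, 40 °C
Reagents that add atoms: none
Why: ring-closing olefin metathesis between the allyl and 2-methylallyl arms should close the six-membered ring and form the trisubstituted C3′=C4′ bond with loss of ethene, without touching either stereocentre.

Step 5
Reactants: 8 cyclohexenol imide
Product: 9 (1R,6S)-6-hydroxy-N-methoxy-N,4-dimethylcyclohex-3-ene-1-carboxamide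
Conditions: MeNH(OMe)·HCl, AlMe3, CH2Cl2, −20 → 0 °C; aqueous Rochelle salt
Reagents that add atoms: N,O-dimethylhydroxylamine hydrochloride, CNOC.Cl
Why: Weinreb transamination of a β-hydroxy imide by the aluminium amide, assisted by the aluminium alkoxide of the cis β-hydroxyl, should release the auxiliary without epimerising C1′.

Step 6
Reactants: 9 hydroxy Weinreb amide
Product: 10 (1R,2S,4S,5R)-2,4,5-trihydroxy-N-methoxy-N,4-dimethylcyclohexane-1-carboxamide (C3′ and C4′ hydroxyls both on the upper face)
Conditions: OsO4 (2 mol%), NMO, acetone/H2O, 0 °C → rt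
Reagents that add atoms: N-methylmorpholine N-oxide, C[N+]1([O-])CCOCC1; water, O
Why: Upjohn dihydroxylation adds both oxygens suprafacially and should occur on the face anti to the cis C1′ carboxamide and C6′ hydroxyl (one of which is always axial over the lower face of the half-chair), setting C3′ (R) and C4′ (S).

Step 7
Reactants: 10 triol amide
Product: 11 C3′,C4′-O-isopropylidene acetal of 10 (C6′ hydroxyl free)
Conditions: 2,2-dimethoxypropane, PPTS (cat.), CH2Cl2, rt
Reagents that add atoms: 2,2-dimethoxypropane, COC(C)(C)OC
Why: acid-catalysed transketalisation closes a dioxolane only across the cis-vicinal diol, because the C6′ hydroxyl lies on the opposite face and cannot be bridged.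

Step 8
Reactants: 11 acetonide Weinreb amide
Product: 12 1-[(1′R,3′R,4′S,6′S)-6′-hydroxy-3′,4′-(isopropylidenedioxy)-4′-methylcyclohexyl]ethan-1-one
Conditions: MeMgBr (3.5 equiv), THF, −20 → 0 °C; aqueous NH4Cl at −20 °C
Reagents that add atoms: methylmagnesium bromide, C[Mg]Br
Why: Weinreb ketone synthesis, in which the magnesium-chelated tetrahedral adduct prevents over-addition and releases the cis β-hydroxy ketone only on mild quench, so C1′ should not epimerise.

Step 9
Reactants: 12 β-hydroxy methyl ketone; 13 5-bromo-2-methylpent-2-ene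
Product: 15 (2S)-2-[(1′R,3′R,4′S,6′S)-6′-hydroxy-3′,4′-(isopropylidenedioxy)-4′-methylcyclohexyl]-6-methylhept-5-en-2-ol, via homoprenylmagnesium bromide 14 (not isolated)
Conditions: 13, Mg, THF, rt; then 12 added at −78 °C, → −20 °C; aqueous NH4Cl
Reagents that add atoms: none
Why: Grignard addition under Cram chelate control, in which the first equivalent forms the C6′ magnesium alkoxide that ties the ketone oxygen into a six-membered chelate cis-fused to the carbocycle, so the homoprenyl group should add to the carbonyl face anti to C2′ (the convex face) and set the tertiary carbinol as (S).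

Step 10
Reactants: 15 tertiary homoprenyl carbinol
Product: 16 (1′R,3′R,4′S,6′S)-1′-[(2S,5R)-5-bromo-2,6,6-trimethyloxan-2-yl]-3′,4′-(isopropylidenedioxy)-4′-methylcyclohexan-6′-ol
Conditions: 2,4,4,6-tetrabromocyclohexa-2,5-dienone (TBCO), MeNO2, 0 °C → rt, dark
Reagents that add atoms: 2,4,4,6-tetrabromocyclohexa-2,5-dien-1-one, O=C1C(Br)=CC(Br)(Br)C=C1Br
Why: bromoetherification, in which the tertiary hydroxyl opens the bromonium ion at its more substituted carbon (6-endo, Markovnikov) through a chair with the bulky cyclohexyl group equatorial and the C–Br bond necessarily equatorial, which should give the 2,5-trans oxane and set C5 as (R).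

Step 11
Reactants: 16 bromo-oxane alcohol
Product: 17 6′-O-tert-butyldimethylsilyl ether of 16
Conditions: TBSOTf, 2,6-lutidine, CH2Cl2, −78 → 0 °C
Reagents that add atoms: tert-butyldimethylsilyl triflate, CC(C)(C)[Si](C)(C)OS(=O)(=O)C(F)(F)F
Why: silylation with the silyl triflate should reach the hindered axial secondary hydroxyl, the only free OH, while the ketal, ether and bromide are inert.

Step 12
Reactants: 17 silyl ether acetonide
Product: 18 6′-O-TBS (3′R,4′S)-3′,4′-cis-diol carrying the (2S,5R)-bromo-oxane at C1′
Conditions: PPTS (0.2 equiv), MeOH, 40 °C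
Reagents that add atoms: none
Why: acid-catalysed transketalisation to methanol should remove the dioxolane while the hindered secondary silyl ether, the tertiary ether and the bromide survive the weak acid.

Step 13
Reactants: 18 cis-diol
Product: 19 cyclic sulfite of 18 (mixture of epimers at sulfur)
Conditions: SOCl2, Et3N, CH2Cl2, 0 °C
Reagents that add atoms: thionyl chloride, O=S(Cl)Cl
Why: cyclic sulfite formation from a cis-vicinal diol and thionyl chloride, buffered by the amine so that the silyl ether is not exposed to HCl.

Step 14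
Reactants: 19 cyclic sulfite
Product: 20 cyclic sulfate of the C3′,C4′ cis-diol (6′-O-TBS, bromo-oxane at C1′)
Conditions: RuCl3·xH2O (cat.), NaIO4, MeCN/H2O, 0 °C
Reagents that add atoms: sodium periodate, [Na+].[O-]I(=O)(=O)=O
Why: RuO4-catalysed oxidation of sulfite to sulfate, for which the substrate is well suited because the oxane has no C–H next to oxygen and no olefin remains.

Step 15
Reactants: 20 cyclic sulfate
Product: 23 6′-O-tert-butyldimethylsilyl ether of the target, via tetrabutylammonium sulfate monoester 21 (not isolated), via bromonium ion 22 (not isolated)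
Conditions: Bu4NBr (1.05 equiv), CH2Cl2, 0 °C → rt; then HCl (2 M in Et2O, 3 equiv), −40 → 0 °C
Reagents that add atoms: tetrabutylammonium bromide, CCCC[N+](CCCC)(CCCC)CCCC.[Br-]; hydrogen chloride, Cl
Why: Proposed new method: bromide opens the cyclic sulfate by SN2 at secondary C3′, whose C–O bond is axial in the chair that keeps the oxanyl group equatorial, so C3′ is inverted and bromine becomes equatorial and cis to C1′, leaving the tertiary sulfate monoester 21; HCl then protonates 21 to the alkyl hydrogen sulfate, which should undergo alkyl–oxygen fission at the tertiary centre with the trans bromine bridging from the lower face (22), and chloride should open 22 at C4′ from the upper face, so that C4′ keeps its configuration by double inversion (Cl equatorial, CH3 axial). The closest known reaction types are halide opening of cyclic sulfates at the less substituted carbon, alkyl–oxygen fission of tertiary alkyl hydrogen sulfates in acid, and retentive substitution of trans β-bromo alcohols and esters through bromonium ions. No ring is closed; two C–halogen bonds and two stereocentres are formed, C3′ by inversion under control of the osmylation-derived C3′–O configuration and C4′ by net retention under control of the bridging bromine. The step needs regioselectivity twice: bromide attack at the secondary rather than the tertiary carbon is secured by SN2 sterics in a non-ionising medium, and chloride attack at C4′ rather than C3′ by the localisation of positive charge on the tertiary carbon of the unsymmetrical bromonium ion, which has to override the diaxial (Fürst–Plattner) preference for C3′. Because the relay can generate the bromonium ion only on the lower face, the diaxial BrCl-type adduct that arises from the upper-face bromonium ion cannot form.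

Step 16
Reactants: 23 silyl ether of the target
Product: 24 (1S,2R,4S,5S)-4-bromo-2-[(2S,5R)-5-bromo-2,6,6-trimethyloxan-2-yl]-5-chloro-5-methylcyclohexan-1-ol (target)
Conditions: HF·pyridine, pyridine, THF, 0 °C → rt
Reagents that add atoms: none
Why: fluoride-mediated Si–O cleavage under buffered, non-basic conditions should free the axial hydroxyl without E2 loss of HBr or HCl from the halides.

**Compound list**

1 | (R)-4-benzyloxazolidin-2-one | O=C1OC[C@@H](Cc2ccccc2)N1 | starting material
2 | pent-4-enoyl chloride | C=CCCC(Cl)=O | starting material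
3 | (4R)-4-benzyl-3-(pent-4-enoyl)-1,3-oxazolidin-2-one | C=CCCC(=O)N1C(=O)OC[C@H]1Cc1ccccc1 | intermediate
4 | 3-methylbut-3-en-1-ol | CC(=C)CCO | starting material
5 | 3-methylbut-3-enal | CC(=C)CC=O | intermediate
6 | dibutylboron (Z)-enolate of 3 (not isolated) | CCCCB(CCCC)O/C(=C\CC=C)N1C(=O)OC[C@H]1Cc1ccccc1 | intermediate
7 | (4R)-4-benzyl-3-[(2R,3S)-3-hydroxy-5-methyl-2-(prop-2-en-1-yl)hex-5-enoyl]-1,3-oxazolidin-2-one | O=C([C@H](CC=C)[C@@H](O)CC(C)=C)N1C(=O)OC[C@H]1Cc1ccccc1 | intermediate
8 | (4R)-4-benzyl-3-[(1R,6S)-6-hydroxy-4-methylcyclohex-3-ene-1-carbonyl]-1,3-oxazolidin-2-one | O=C([C@@H]1CC=C(C)C[C@@H]1O)N1C(=O)OC[C@H]1Cc1ccccc1 | intermediate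
9 | (1R,6S)-6-hydroxy-N-methoxy-N,4-dimethylcyclohex-3-ene-1-carboxamide | CON(C)C(=O)[C@@H]1CC=C(C)C[C@@H]1O | intermediate
10 | (1R,2S,4S,5R)-2,4,5-trihydroxy-N-methoxy-N,4-dimethylcyclohexane-1-carboxamide | CON(C)C(=O)[C@@H]1C[C@@H](O)[C@@](C)(O)C[C@@H]1O | intermediate
11 | C3′,C4′-acetonide of 10 (1′R,3′R,4′S,6′S; C6′–OH free) | CON(C)C(=O)[C@@H]1C[C@H]2OC(C)(C)O[C@@]2(C)C[C@@H]1O | intermediate
12 | 1-[(1′R,3′R,4′S,6′S)-6′-hydroxy-3′,4′-(isopropylidenedioxy)-4′-methylcyclohexyl]ethan-1-one | CC(=O)[C@@H]1C[C@H]2OC(C)(C)O[C@@]2(C)C[C@@H]1O | intermediate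
13 | 5-bromo-2-methylpent-2-ene | CC(C)=CCCBr | starting material
14 | 4-methylpent-3-en-1-ylmagnesium bromide (not isolated) | CC(C)=CCC[Mg]Br | intermediate
15 | (2S)-2-[(1′R,3′R,4′S,6′S)-6′-hydroxy-3′,4′-(isopropylidenedioxy)-4′-methylcyclohexyl]-6-methylhept-5-en-2-ol | CC(C)=CCC[C@](C)(O)[C@@H]1C[C@H]2OC(C)(C)O[C@@]2(C)C[C@@H]1O | intermediate
16 | (1′R,3′R,4′S,6′S)-1′-[(2S,5R)-5-bromo-2,6,6-trimethyloxan-2-yl]-3′,4′-(isopropylidenedioxy)-4′-methylcyclohexan-6′-ol | CC1(C)O[C@](C)([C@@H]2C[C@H]3OC(C)(C)O[C@@]3(C)C[C@@H]2O)CC[C@H]1Br | intermediate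
17 | 6′-O-tert-butyldimethylsilyl ether of 16 | CC1(C)O[C@](C)([C@@H]2C[C@H]3OC(C)(C)O[C@@]3(C)C[C@@H]2O[Si](C)(C)C(C)(C)C)CC[C@H]1Br | intermediate
18 | 6′-O-TBS (3′R,4′S)-3′,4′-cis-diol with the (2S,5R)-bromo-oxane at C1′ | CC1(C)O[C@](C)([C@@H]2C[C@@H](O)[C@@](C)(O)C[C@@H]2O[Si](C)(C)C(C)(C)C)CC[C@H]1Br | intermediate
19 | cyclic sulfite of 18 (epimers at sulfur) | CC1(C)O[C@](C)([C@@H]2C[C@H]3OS(=O)O[C@@]3(C)C[C@@H]2O[Si](C)(C)C(C)(C)C)CC[C@H]1Br | intermediate
20 | cyclic sulfate of 18 (key-step precursor) | CC1(C)O[C@](C)([C@@H]2C[C@H]3OS(=O)(=O)O[C@@]3(C)C[C@@H]2O[Si](C)(C)C(C)(C)C)CC[C@H]1Br | intermediate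
21 | tetrabutylammonium (3′S,4′S)-3′-bromo-4′-sulfate monoester (not isolated) | CC1(C)O[C@](C)([C@@H]2C[C@H](Br)[C@@](C)(OS(=O)(=O)[O-])C[C@@H]2O[Si](C)(C)C(C)(C)C)CC[C@H]1Br.CCCC[N+](CCCC)(CCCC)CCCC | intermediate
22 | C3′,C4′ bromonium ion bridged on the lower face, hydrogen sulfate salt (not isolated) | CC1(C)O[C@](C)([C@@H]2C[C@@H]3[Br+][C@]3(C)C[C@@H]2O[Si](C)(C)C(C)(C)C)CC[C@H]1Br.OS(=O)(=O)[O-] | intermediate
23 | 6′-O-tert-butyldimethylsilyl ether of the target | CC1(C)O[C@](C)([C@@H]2C[C@H](Br)[C@@](C)(Cl)C[C@@H]2O[Si](C)(C)C(C)(C)C)CC[C@H]1Br | intermediate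
24 | (1S,2R,4S,5S)-4-bromo-2-[(2S,5R)-5-bromo-2,6,6-trimethyloxan-2-yl]-5-chloro-5-methylcyclohexan-1-ol | CC1(C)O[C@](C)([C@@H]2C[C@H](Br)[C@@](C)(Cl)C[C@@H]2O)CC[C@H]1Br | target

**Step count and risks**

Total step count: 16. Longest linear sequence: 15 steps (steps 1 and 3–16; step 2 is a one-step branch that supplies aldehyde 5).

Steps most likely to fail:

1. Step 15 (proposed method). After bromide opening, heterolysis of the β-bromo tertiary sulfate may lag. Bromine retards ionisation inductively, and its assistance needs an antiperiplanar Br–C–C–O arrangement that is reached only in a twist form or in the chair with the oxanyl group axial. E1 proton loss to allylic bromides, chloride attack at C3′ in the diaxial sense, halophilic bromine transfer or premature loss of the silyl ether could then compete. Fallback with known chemistry, setting out from 20 and returning at 23: the bromide opening is run alone (Bu4NBr, CH2Cl2) to 21, and the sulfate monoester is hydrolysed with catalytic H2SO4 and one equivalent of water in THF to the isolable trans bromohydrin, the 6′-O-TBS (3′S,4′S)-3′-bromo-4′-hydroxy compound F1. F1 is purified and then treated with anhydrous HCl in CH2Cl2 at −20 °C. This is the classical conversion of a tertiary alcohol into its chloride, which for a trans β-bromo alcohol proceeds with retention through the bridged bromonium ion and should give 23. The two substitutions can then be optimised and analysed separately.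

2. Step 10. The bromonium ion may be captured at the secondary carbon (5-exo closure to an oxolane) or through a boat transition state (C5 epimer), and the liberated acid may erode the acetonide. Fallback setting out from 15 and returning at 16: intramolecular alkoxymercuration with mercury bis(trifluoroacetate), Hg(OCOCF3)2, in MeCN at −20 °C, which is more strictly Markovnikov than bromonium capture, should give the oxan-5-ylmercury trifluoroacetate F2. Aqueous KBr exchanges it to the oxan-5-ylmercury bromide F3, which is isolated. Bromodemercuration of F3 with Br2 in pyridine at 0 °C in the dark, a polar substitution at carbon that retains configuration, should then give 16.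

3. Step 6. Facial selectivity of the osmylation may be poor, because the free hydroxyl and the carboxamide shield the lower face only modestly. Fallback setting out from 9 and returning at 11: the C6′ hydroxyl is first silylated (TESCl, imidazole, CH2Cl2) to the triethylsilyl ether F4, whose bulky axial silyloxy group should block the lower face. Osmylation (OsO4 cat., NMO) then gives the triethylsilyl-protected upper-face diol F5. Treatment of F5 with 2,2-dimethoxypropane and camphorsulfonic acid, followed by methanol, should form the acetonide and remove the labile silyl ether in the same operation, giving 11.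

Further compounds
F1 | step 15 | 6′-O-TBS (3′S,4′S)-3′-bromo-4′-hydroxy compound (trans bromohydrin of the bromo-oxane cyclohexane) | CC1(C)O[C@](C)([C@@H]2C[C@H](Br)[C@@](C)(O)C[C@@H]2O[Si](C)(C)C(C)(C)C)CC[C@H]1Br
F2 | step 10 | [(3R,6S)-6-(acetonide-protected hydroxycyclohexyl)-2,2,6-trimethyloxan-3-yl]mercury trifluoroacetate | CC1(C)O[C@](C)([C@@H]2C[C@H]3OC(C)(C)O[C@@]3(C)C[C@@H]2O)CC[C@H]1[Hg]OC(=O)C(F)(F)F
F3 | step 10 | [(3R,6S)-6-(acetonide-protected hydroxycyclohexyl)-2,2,6-trimethyloxan-3-yl]mercury bromide | CC1(C)O[C@](C)([C@@H]2C[C@H]3OC(C)(C)O[C@@]3(C)C[C@@H]2O)CC[C@H]1[Hg]Br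
F4 | step 6 | (1R,6S)-N-methoxy-N,4-dimethyl-6-(triethylsilyloxy)cyclohex-3-ene-1-carboxamide | CON(C)C(=O)[C@@H]1CC=C(C)C[C@@H]1O[Si](CC)(CC)CC
F5 | step 6 | (1R,2S,4S,5R)-4,5-dihydroxy-N-methoxy-N,4-dimethyl-2-(triethylsilyloxy)cyclohexane-1-carboxamide | CON(C)C(=O)[C@@H]1C[C@@H](O)[C@@](C)(O)C[C@@H]1O[Si](CC)(CC)CC
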